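## Structural features

The target 17 (C29H26O4) is a macrocyclic bis(bibenzyl). Four benzene rings are joined in the cyclic order A–O–B–CH2CH2–C–O–D–CH2CH2–A, which gives one 19-membered ring (shortest path: three atoms each of rings A, C and D, four of ring B, two ether oxygens, four CH2). Taking C1 as the bridge-bearing carbon of every ring:

| Ring | Ether oxygen | Other substituent |
|---|---|---|
| A | C3 | OMe at C4 |
| B | C4 | none |
| C | C3 | free OH at C4 |
| D | C3 | none |

There is no stereocentre, so nothing stereochemical has to be set. The only sensitive group is the electron-rich 2-aryloxyphenol of ring C, which is prone to oxidation; the ethers and benzylic CH2 groups are robust.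

The difficulty is threefold:
- A flexible large ring with no polar handle in its bridges has to be closed.
- Both diaryl ether bonds end on a carbon ortho to an oxygen substituent of an electron-rich ring, which is not activated for SNAr and is hindered for copper.
- C4–OMe of ring A has to be told apart from C4–OH of ring C, although the two rings have the same substitution pattern.

The key step exploits the triad C1(alkyl)/C3(O-aryl)/C4(O) of ring A together with the para relation of O–C4 and C1–CH2 in ring B. This is the pattern left when the oxygen of one 4-alkylphenol is joined oxidatively to the ortho carbon of another, the coupling presumed to build such skeletons in liverworts. Read backwards, the oxygen on C4 of ring A must be a free phenol when the ring closes, and that singles it out for methylation.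

## Logic of the disconnections

**17 ⇒ 16.** One C–Br bond (C5, ring A), two C–Cl bonds (C3 and C5, ring B) and the O–CH2Ph bond (C4–O, ring C) are put back. These four groups are the control elements of the key step, and all of them answer to one hydrogenolysis. The skeleton does not change, but the sensitive phenol stays masked to the end. The forward step must cleave four bonds of three kinds without touching the diaryl ethers.

**16 ⇒ 15.** The O–CH3 bond on C4 of ring A is cut. In 15 this oxygen is the only free hydroxyl, so the OMe/OH distinction follows from the history of the molecule and needs no selective reagent. The forward step must alkylate a phenol flanked by Br and an aryloxy group.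

**15 ⇒ 12 (key).** The bond C3(ring A)–O(ring B) is cut, which opens the 19-membered ring. In one sentence: oxidative C–O coupling of the two terminal phenols of open-chain 12 closes the macrocycle. The cut removes the large ring, one of the two hindered ethers and the oxygen-differentiation problem together. It leaves a chain with a single diaryl ether and two plain 4-alkylphenol ends. The forward step must run in one direction only (oxygen of ring B onto ring A), must beat intermolecular coupling, and must exclude C–C coupling. This is why ring A carries Br and ring B carries Cl.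

**12 ⇒ 11.** The two C–Br bonds at C3 and C5 of ring A are cut. Bromine cannot pass through the palladium steps, so it has to come after them. Ring A is the only ring with a free OH and open ortho positions. The forward step needs site selectivity among four rings.

**11 ⇒ 10.** The O–C(CH3)3 bond on C4 of ring A is cut. The group comes with a purchasable building block and keeps ring A silent through ylide, borane and palladium chemistry. The forward step must release it without loss of the benzyl ether.

**10 ⇒ 7 + 8.** The bond C1(ring B)–CH2 is cut. This sp2–sp3 bond delivers the B–C bridge already saturated, so no alkene reduction endangers C–Cl or O-benzyl, and 8 brings the chlorine code ready-made. The forward step needs terminal hydroboration and insertion into C–Br in preference to C–Cl.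

**7 ⇒ 6.** The C=CH2 bond on C1 of ring C is cut, a one-carbon extension of an aldehyde. The forward step only needs a non-enolisable aldehyde.

**6 ⇒ 3 + 4.** The bond C1(ring D)–CH2 is cut for the same reason as in 10. The whole A–D bridge and ring A arrive in one operation. The forward step must spare the aldehyde of 3.

**3 ⇒ 1 + 2.** The bond O–C3(ring D) is cut. It is the only ether of the route that needs a metal, and it is made first, on small pieces. It gives two different handles (CHO on ring C, Br on ring D) that fix the order of the two chain extensions. The forward step must leave C–Br intact.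

## Other disconnections considered

Alternative 1: (the first that comes to mind) The cut is the central C–C bond of the A–D bridge, written as C=C. The forward key step is an intramolecular Wittig reaction of the formyl phosphonium salt A1 to the macrocyclic stilbene A2, followed by hydrogenation with loss of benzyl to 17. The chosen plan is preferred for three reasons:
- The closure takes place at the least demanding bond of the molecule.
- Both hindered ethers would still have to be made by separate copper couplings beforehand.
- The two termini need their own redox and activation operations (carbonyl to alcohol to halide to phosphonium, plus masking of the second aldehyde). The count should therefore exceed nine steps, and the OMe/OH problem gains nothing.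

Alternative 2: The cut is the O–C3 bond of ring C, after ring C has been taken back to a 4-substituted cyclohexanone whose two α-carbons are equivalent. In the forward key step the ring D phenoxide of bromoketone A3 displaces the α-bromide to give the macrocyclic 2-aryloxycyclohexanone A4. Twofold dehydrogenation then gives 17 with its OH unprotected. The idea is attractive, but there are four objections:
- The alicyclic ring with its 2-arylethyl arm costs more steps than an aromatic building block.
- The α-bromination has to be done beside a free, electron-rich phenol.
- The Favorskii and dehydrobromination channels of A3 are unimolecular or base-driven, so dilution does not suppress them while it does slow the ring closure.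
- Dehydrogenation next to an aryloxy leaving group could reopen the macrocycle by elimination.

Alternative 3: The cut is the B–C bridge with a sulfonyl group inserted between its two CH2 groups. The forward key step is a Ramberg–Bäcklund ring contraction of the 20-membered sulfone A5 to the stilbene A6, followed by hydrogenation to 17. Closure at soft sulfur should be efficient. However, four operations (closure, oxidation, contraction, reduction) are spent on one unproblematic C–C bond. Both ethers must already be in place. The strongly basic, halogenating medium of the contraction meets three electron-rich rings.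

Key step: step 7

Assumption: the 19-membered ring is taken to be conformationally mobile at room temperature, so no planar or axial chirality has to be controlled. Compounds 1, 2, 4 and 8 are taken as purchasable.

## Steps

Step 1
Reactants: 1 4-(benzyloxy)-3-hydroxybenzaldehyde; 2 (3-bromophenyl)boronic acid
Product: 3 4-(benzyloxy)-3-(3-bromophenoxy)benzaldehyde
Conditions: Cu(OAc)2, pyridine, 4 Å MS, CH2Cl2, air, rt
Reagents that add atoms: none
Why: Chan–Lam O-arylation, in which the phenolate of 1 and the aryl group of 2 meet on copper and reductive elimination from trivalent copper forms the O–C3(ring D) bond at room temperature. The C–Br bond and the aldehyde are inert to copper acetate under these conditions, so 3 carries two different handles.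

Step 2
Reactants: 3 4-(benzyloxy)-3-(3-bromophenoxy)benzaldehyde; 4 1-tert-butoxy-4-vinylbenzene
Product: 6 4-(benzyloxy)-3-{3-[2-(4-tert-butoxyphenyl)ethyl]phenoxy}benzaldehyde, via alkylborane 5 (not isolated)
Conditions: 4, 9-BBN (slight deficit), THF, 0 °C to rt; then 3, Pd(dppf)Cl2, aq. K3PO4, DMF, 50 °C
Reagents that add atoms: none
Why: Anti-Markovnikov hydroboration of the styrene followed by B-alkyl Suzuki–Miyaura coupling gives the saturated A–D bridge directly. No B–H is left for the aldehyde, and aqueous phosphate turns 5 into its borate, which should transmetalate rather than transfer hydride.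

Step 3
Reactants: 6 4-(benzyloxy)-3-{3-[2-(4-tert-butoxyphenyl)ethyl]phenoxy}benzaldehyde
Product: 7 1-(benzyloxy)-2-{3-[2-(4-tert-butoxyphenyl)ethyl]phenoxy}-4-vinylbenzene
Conditions: MePPh3Br, KOtBu, THF, 0 °C to rt
Reagents that add atoms: methyltriphenylphosphonium bromide, C[P+](c1ccccc1)(c1ccccc1)c1ccccc1.[Br-]
Why: Wittig methylenation of a non-enolisable aromatic aldehyde; all ether groups are inert to the ylide.

Step 4
Reactants: 7 1-(benzyloxy)-2-{3-[2-(4-tert-butoxyphenyl)ethyl]phenoxy}-4-vinylbenzene; 8 4-bromo-2,6-dichlorophenol
Product: 10 4-[2-(4-(benzyloxy)-3-{3-[2-(4-tert-butoxyphenyl)ethyl]phenoxy}phenyl)ethyl]-2,6-dichlorophenol, via alkylborane 9 (not isolated)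
Conditions: 7, 9-BBN, THF, rt; then 8, Pd(dppf)Cl2, aq. K3PO4 (excess), DMF, 65 °C; mild acid work-up
Reagents that add atoms: none
Why: Same hydroboration/B-alkyl Suzuki–Miyaura sequence; zerovalent palladium should insert into the C–Br bond of 8 much faster than into the two flanked C–Cl bonds, and the extra base carries 8 as a phenoxide whose donor power is damped by the chlorine atoms. The B–C bridge forms without any alkene reduction, so C–Cl and O-benzyl survive.

Step 5
Reactants: 10 4-[2-(4-(benzyloxy)-3-{3-[2-(4-tert-butoxyphenyl)ethyl]phenoxy}phenyl)ethyl]-2,6-dichlorophenol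
Product: 11 4-[2-(4-(benzyloxy)-3-{3-[2-(4-hydroxyphenyl)ethyl]phenoxy}phenyl)ethyl]-2,6-dichlorophenol
Conditions: TFA, CH2Cl2, 0 °C to rt
Reagents that add atoms: none
Why: Acidolysis of an aryl tert-butyl ether by E1 loss of isobutene; the aryl benzyl ether, the diaryl ether and the C–Cl bonds should be stable to dilute TFA at or below room temperature.

Step 6
Reactants: 11 4-[2-(4-(benzyloxy)-3-{3-[2-(4-hydroxyphenyl)ethyl]phenoxy}phenyl)ethyl]-2,6-dichlorophenol
Product: 12 4-[2-(4-(benzyloxy)-3-{3-[2-(3,5-dibromo-4-hydroxyphenyl)ethyl]phenoxy}phenyl)ethyl]-2,6-dichlorophenol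
Conditions: NBS (2 equiv), diisopropylamine (cat.), CH2Cl2, 0 °C, dark
Reagents that add atoms: N-bromosuccinimide, O=C1CCC(=O)N1Br
Why: Amine-assisted ortho-bromination of a phenol (electrophilic aromatic substitution): ring A is the only ring with a free OH and open ortho positions, ring B is fully blocked, and rings C and D are only ethers. A stray bromine on ring C or D would be harmless, because step 9 removes every C–Br bond.

Step 7
Reactants: 12 4-[2-(4-(benzyloxy)-3-{3-[2-(3,5-dibromo-4-hydroxyphenyl)ethyl]phenoxy}phenyl)ethyl]-2,6-dichlorophenol
Product: 15 macrocyclic bromophenol (ring A C4-OH and C5-Br; ring B C3-Cl and C5-Cl; ring C C4-OBn), via bromodienone 13 (not isolated), via methoxydienone 14 (not isolated)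
Conditions: Tl(NO3)3·3H2O, MeOH/CH2Cl2, slow addition of 12 to 1 mM, −20 to 0 °C; concentrate; then Zn, AcOH/THF, rt
Reagents that add atoms: none
Why: Trivalent thallium binds the two acidic phenols of 12 in exchange for nitrate and takes two electrons, which puts ring A at the phenoxyl/phenoxenium level with spin and charge on C3 and C5 (both C–Br) and on C1 (blocked by the bridge). The oxygen on C4 of ring B bonds to C3 of ring A to give bromodienone 13, bromide leaves, methanol caps C1 to give the non-phenolic and therefore over-oxidation-proof quinol ether 14, and zinc in acetic acid expels the methoxy group reductively and rearomatises ring A to 15. The closest known reaction type is the thallium trinitrate (or anodic) oxidative coupling of 2,6-dihalo-4-alkylphenols to 2-aryloxyphenols, known also for closing macrocyclic diaryl ethers of the isodityrosine class, and it copies the phenol coupling presumed for the biosynthesis of bis(bibenzyls). One ring is closed, the 19-membered one, by end-to-end attack of an oxygen nucleophile on a ring carbon that becomes a ring member; high dilution and slow addition hold back dimers, and a thallium centre carrying both phenolates at once should bring the chain ends together. No lasting stereocentre is formed, since the sp3 carbons C3 in 13 and C1 in 14 are racemic, transient and erased on aromatisation. The selectivity that counts is the direction of coupling, because attack of the ring A oxygen on ring B would also give a 19-membered ring; the halogen code secures it, as the dibromophenol should be the more easily oxidised partner and bromide the better leaving group in the irreversible step, while the more acidic dichlorophenol is the better oxygen donor. C–C coupling is excluded because every ortho and para position of both phenols is substituted, and ring C cannot bind thallium because its oxygen is benzylated. Capture of an oxidised ring by methanol without ring closure is not destructive, since the zinc treatment should return such quinol ethers to 12 for another pass.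

Step 8
Reactants: 15 macrocyclic bromophenol (ring A C4-OH and C5-Br; ring B C3-Cl and C5-Cl; ring C C4-OBn)
Product: 16 macrocyclic methyl ether (ring A C4-OMe and C5-Br; ring B C3-Cl and C5-Cl; ring C C4-OBn)
Conditions: MeI, K2CO3, DMF, rt
Reagents that add atoms: iodomethane, CI
Why: Williamson methylation; the C4–OH of ring A is the only free hydroxyl in 15 and is acidified by the ortho bromine, so no selectivity is required.

Step 9
Reactants: 16 macrocyclic methyl ether (ring A C4-OMe and C5-Br; ring B C3-Cl and C5-Cl; ring C C4-OBn)
Product: 17 target CNP0132125.0
Conditions: H2 (1–4 atm), Pd/C, NaOAc, MeOH/THF, rt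
Reagents that add atoms: none
Why: Catalytic hydrogenolysis: Pd/C cleaves the benzyl ether and, with NaOAc as acid scavenger, reduces the C–Br and both C–Cl bonds, while diaryl ethers, OMe and the arenes are inert. All control elements of the key step leave in one operation.

## Compound list

1 | 4-(benzyloxy)-3-hydroxybenzaldehyde | O=Cc1ccc(OCc2ccccc2)c(O)c1 | starting material
2 | (3-bromophenyl)boronic acid | OB(O)c1cccc(Br)c1 | starting material
3 | 4-(benzyloxy)-3-(3-bromophenoxy)benzaldehyde | O=Cc1ccc(OCc2ccccc2)c(Oc2cccc(Br)c2)c1 | intermediate
4 | 1-tert-butoxy-4-vinylbenzene | C=Cc1ccc(OC(C)(C)C)cc1 | starting material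
5 | 9-[2-(4-tert-butoxyphenyl)ethyl]-9-borabicyclo[3.3.1]nonane | CC(C)(C)Oc1ccc(CCB2C3CCCC2CCC3)cc1 | intermediate
6 | 4-(benzyloxy)-3-{3-[2-(4-tert-butoxyphenyl)ethyl]phenoxy}benzaldehyde | O=Cc1ccc(OCc2ccccc2)c(Oc2cccc(CCc3ccc(OC(C)(C)C)cc3)c2)c1 | intermediate
7 | 1-(benzyloxy)-2-{3-[2-(4-tert-butoxyphenyl)ethyl]phenoxy}-4-vinylbenzene | C=Cc1ccc(OCc2ccccc2)c(Oc2cccc(CCc3ccc(OC(C)(C)C)cc3)c2)c1 | intermediate
8 | 4-bromo-2,6-dichlorophenol | Oc1c(Cl)cc(Br)cc1Cl | starting material
9 | 9-BBN adduct of 7 (boron on the terminal CH2 of the ring C side chain) | CC(C)(C)Oc1ccc(CCc2cccc(Oc3cc(CCB4C5CCCC4CCC5)ccc3OCc3ccccc3)c2)cc1 | intermediate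
10 | 4-[2-(4-(benzyloxy)-3-{3-[2-(4-tert-butoxyphenyl)ethyl]phenoxy}phenyl)ethyl]-2,6-dichlorophenol | CC(C)(C)Oc1ccc(CCc2cccc(Oc3cc(CCc4cc(Cl)c(O)c(Cl)c4)ccc3OCc3ccccc3)c2)cc1 | intermediate
11 | 4-[2-(4-(benzyloxy)-3-{3-[2-(4-hydroxyphenyl)ethyl]phenoxy}phenyl)ethyl]-2,6-dichlorophenol | Oc1ccc(CCc2cccc(Oc3cc(CCc4cc(Cl)c(O)c(Cl)c4)ccc3OCc3ccccc3)c2)cc1 | intermediate
12 | 4-[2-(4-(benzyloxy)-3-{3-[2-(3,5-dibromo-4-hydroxyphenyl)ethyl]phenoxy}phenyl)ethyl]-2,6-dichlorophenol | Oc1c(Br)cc(CCc2cccc(Oc3cc(CCc4cc(Cl)c(O)c(Cl)c4)ccc3OCc3ccccc3)c2)cc1Br | intermediate
13 | macrocyclic bromodienone: ring A as 6-aryloxy-2,6-dibromocyclohexa-2,4-dien-1-one (C4=O; C3 sp3 with Br and O-ring B; C5-Br), racemic, rest as in 15 | O=C1C(Br)=CC2=CC1(Br)Oc1c(Cl)cc(cc1Cl)CCc1ccc(OCc3ccccc3)c(c1)Oc1cccc(c1)CC2 | intermediate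
14 | macrocyclic methoxydienone: ring A as 2-aryloxy-6-bromo-4-methoxycyclohexa-2,5-dien-1-one (C4=O; C1 sp3 with OMe and bridge), racemic, rest as in 15 | O=C1C(Br)=CC2(OC)C=C1Oc1c(Cl)cc(cc1Cl)CCc1ccc(OCc3ccccc3)c(c1)Oc1cccc(c1)CC2 | intermediate
15 | macrocyclic bromophenol: 17 with OH in place of OMe on ring A C4, Br on ring A C5, Cl on ring B C3 and C5, OBn on ring C C4 | Oc1c(Br)cc2cc1Oc1c(Cl)cc(cc1Cl)CCc1ccc(OCc3ccccc3)c(c1)Oc1cccc(c1)CC2 | intermediate
16 | methyl ether of 15 | COc1c(Br)cc2cc1Oc1c(Cl)cc(cc1Cl)CCc1ccc(OCc3ccccc3)c(c1)Oc1cccc(c1)CC2 | intermediate
17 | CNP0132125.0, achiral macrocyclic bis(bibenzyl) | COc1ccc2cc1Oc1ccc(cc1)CCc1ccc(O)c(c1)Oc1cccc(c1)CC2 | target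

## Step count and least certain steps

Total steps: 9. Longest linear sequence: 9 (from 1 to 17; 2, 4 and 8 enter as purchased).

**Step 7 (key step).** Four things are most likely to go wrong:
- Intermolecular coupling may outrun the entropically costly closure of a chain that has no conformational bias.
- Methanol may capture the oxidised rings faster than the ring closes, so that material only cycles back after the zinc treatment.
- The direction of coupling may erode if the difference between the bromo- and chlorophenol is too small.
- Outer-sphere oxidation of the electron-rich ring C may compete.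

The fallback sets out from 3 and comes back at 17. It moves the ring closure to the C1(ring B)–CH2 bond.
- Isovanillin and 4-chlorophenylboronic acid are joined under the conditions of step 1 to 3-(4-chlorophenoxy)-4-methoxybenzaldehyde F1.
- Wittig methylenation gives 2-(4-chlorophenoxy)-1-methoxy-4-vinylbenzene F2.
- Hydroboration with 9-BBN gives alkylborane F3, which is coupled with the bromide of 3 (Pd(dppf)Cl2, K3PO4; the C–Cl bond stays) to the aldehyde F4.
- Methylenation gives the styrene F5, and hydroboration gives alkylborane F6.
- Slow addition of F6 to Pd(OAc)2, SPhos and K3PO4 at high dilution closes the ring by an intramolecular B-alkyl Suzuki–Miyaura coupling to the O-benzyl ether of the target F7.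
- Hydrogenolysis (H2, Pd/C) gives 17.

**Step 2.** The most likely failure is hydride transfer from the alkylborane or from residual B–H to the aldehyde. Protodeboronation or β-hydride elimination may also consume the alkyl partner. The fallback sets out from 3 and 4 and comes back at 6. A Heck reaction (Pd(OAc)2, P(o-tol)3, NaOAc, DMF, 100 °C) forms the sp2–sp2 bond and gives the (E)-stilbene aldehyde F8. Its alkene is then saturated with H2 over Pd/C poisoned with Ph2S, which should spare the aldehyde and the benzyl ether.

**Step 4.** Oxidative addition into the electron-rich bromophenoxide may be slow, which leaves time for decay of the alkylborane and for some insertion into C–Cl. The fallback sets out from 8 and 9 and comes back at 11. Compound 8 is converted with chloromethyl methyl ether and diisopropylethylamine into 5-bromo-1,3-dichloro-2-(methoxymethoxy)benzene F9. This neutral aryl bromide is coupled with 9 to the doubly protected chain F10. The TFA treatment of step 5, with a trace of water, then removes both acid-labile groups at once and gives 11.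

**Step 9.** Hydrodechlorination may stall at the two C–Cl bonds that flank the ether oxygen, because they are shielded and released halide poisons the palladium surface. Debenzylation is faster, so partly dehalogenated phenols would accumulate. The fallback sets out from 16 and comes back at 17. The benzyl ether is cleaved first by a Lewis acid (BCl3, pentamethylbenzene, CH2Cl2, −78 °C) to the free phenol F11. As its phenoxide, F11 dissolves in aqueous methanolic NaOH and is dehalogenated there with Ni–Al alloy, a dissolving-metal reduction that does not depend on a palladium surface.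

## Further compounds

F1 | step 7 | 3-(4-chlorophenoxy)-4-methoxybenzaldehyde | COc1ccc(C=O)cc1Oc1ccc(Cl)cc1
F2 | step 7 | 2-(4-chlorophenoxy)-1-methoxy-4-vinylbenzene | COc1ccc(C=C)cc1Oc1ccc(Cl)cc1
F3 | step 7 | 9-BBN adduct of F2 | COc1ccc(CCB2C3CCCC2CCC3)cc1Oc1ccc(Cl)cc1
F4 | step 7 | 4-(benzyloxy)-3-(3-{2-[3-(4-chlorophenoxy)-4-methoxyphenyl]ethyl}phenoxy)benzaldehyde | COc1ccc(CCc2cccc(Oc3cc(C=O)ccc3OCc3ccccc3)c2)cc1Oc1ccc(Cl)cc1
F5 | step 7 | vinyl compound from F4 (CH=CH2 in place of CHO) | COc1ccc(CCc2cccc(Oc3cc(C=C)ccc3OCc3ccccc3)c2)cc1Oc1ccc(Cl)cc1
F6 | step 7 | 9-BBN adduct of F5 | COc1ccc(CCc2cccc(Oc3cc(CCB4C5CCCC4CCC5)ccc3OCc3ccccc3)c2)cc1Oc1ccc(Cl)cc1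
F7 | step 7 | O-benzyl ether of 17 (ring C C4-OBn) | COc1ccc2cc1Oc1ccc(cc1)CCc1ccc(OCc3ccccc3)c(c1)Oc1cccc(c1)CC2
F8 | step 2 | 4-(benzyloxy)-3-{3-[(E)-2-(4-tert-butoxyphenyl)ethenyl]phenoxy}benzaldehyde | O=Cc1ccc(OCc2ccccc2)c(Oc2cccc(/C=C/c3ccc(OC(C)(C)C)cc3)c2)c1
F9 | step 4 | 5-bromo-1,3-dichloro-2-(methoxymethoxy)benzene | COCOc1c(Cl)cc(Br)cc1Cl
F10 | step 4 | methoxymethyl ether of 10 | CC(C)(C)Oc1ccc(CCc2cccc(Oc3cc(CCc4cc(Cl)c(OCOC)c(Cl)c4)ccc3OCc3ccccc3)c2)cc1
F11 | step 9 | debenzylated 16 (ring C C4-OH; Br and two Cl retained) | COc1c(Br)cc2cc1Oc1c(Cl)cc(cc1Cl)CCc1ccc(O)c(c1)Oc1cccc(c1)CC2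
A1 | alternative 1 | formyl phosphonium bromide (CHO on ring A C1, CH2PPh3 on ring D C1, ring C C4-OBn) | COc1ccc(C=O)cc1Oc1ccc(cc1)CCc1ccc(OCc2ccccc2)c(c1)Oc1cccc(C[P+](c2ccccc2)(c2ccccc2)c2ccccc2)c1.[Br-]
A2 | alternative 1 | macrocyclic stilbene (C=C in the A–D bridge, E/Z not fixed) | COc1ccc2cc1Oc1ccc(cc1)CCc1ccc(OCc3ccccc3)c(c1)Oc1cccc(c1)C=C2
A3 | alternative 2 | open-chain 2-bromo-4-(2-arylethyl)cyclohexanone with free ring D phenol (diastereomers not fixed) | COc1ccc(CCc2cccc(O)c2)cc1Oc1ccc(CCC2CCC(=O)C(Br)C2)cc1
A4 | alternative 2 | macrocyclic 2-aryloxycyclohexanone (ring C alicyclic, diastereomers not fixed) | COc1ccc2cc1Oc1ccc(cc1)CCC1CCC(=O)C(C1)Oc1cccc(c1)CC2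
A5 | alternative 3 | 20-membered dibenzyl sulfone (SO2 within the B–C bridge) | COc1ccc2cc1Oc1ccc(cc1)CS(=O)(=O)Cc1ccc(OCc3ccccc3)c(c1)Oc1cccc(c1)CC2
A6 | alternative 3 | macrocyclic stilbene (C=C in the B–C bridge, E/Z not fixed) | COc1ccc2cc1Oc1ccc(cc1)C=Cc1ccc(OCc3ccccc3)c(c1)Oc1cccc(c1)CC2
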